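**Plan**
The ring of the target is the enol form of a cyclohexane-1,2,4,5-tetraone. C3 (hexadecyl-bearing) lies between the carbonyl-level carbons C2 and C4, and C6 (H-bearing) between C1 and C5, so C2–C3 and C1–C6 are both Claisen bonds.
Retrosynthesis cuts O5–CH3, then C2–C3 (ring opening to an acyclic 2,4,5-trioxo ester), then C1–C6 (oxalate Claisen), then C4–C5 (acyl-anion addition to a stearic Weinreb amide).
Forward, stearoyl chloride supplies C4, C3 and the chain, ethyl vinyl ether supplies C5 and C6, and diethyl oxalate supplies C1 and C2.
The C22 chain is assembled first; the only ring then closes by Dieckmann condensation at the quinone oxidation level, and O5 is methylated last.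
Stereochemistry: the target has no stereocentre and no configurable double bond, so nothing has to be set.

Key step: step 4

Remark: the target is achiral, so the structure given is its only stereoisomer. Compounds 8 and 9 are written as one tautomer each: 8 should exist largely as an enol, and 9 is the enol form of 3-hexadecylcyclohexane-1,2,4,5-tetraone.

**Step 1**
Reactants: 1 octadecanoyl chloride (stearoyl chloride)
Product: 2 N-methoxy-N-methyloctadecanamide
Conditions: MeNH(OMe)·HCl, K2CO3, CH2Cl2/H2O, 0 °C → rt
Reagents that add atoms: N,O-dimethylhydroxylamine hydrochloride, CNOC.Cl
Why: Schotten–Baumann acylation, in which the hydroxylamine freed by carbonate attacks the acid chloride much faster than water does and the Weinreb amide formed is stable to the aqueous base.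

**Step 2**
Reactants: 2 N-methoxy-N-methyloctadecanamide; 3 ethyl vinyl ether
Product: 6 icosane-2,3-dione, via 1-ethoxyvinyllithium 4 (not isolated), via 2-ethoxyicos-1-en-3-one 5 (not isolated)
Conditions: 3, t-BuLi, THF, −78 → 0 °C; then 2, −78 → 0 °C; then 2 M HCl, THF, rt
Reagents that add atoms: water, O
Why: α-Lithiated ethyl vinyl ether is an acetyl-anion equivalent that adds once to the Weinreb amide because the N-methoxy chelate holds the tetrahedral adduct until the acid quench, which releases the ketone and hydrolyses the enol ether to the second carbonyl (Weinreb ketone synthesis followed by enol ether hydrolysis).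

**Step 3**
Reactants: 6 icosane-2,3-dione; 7 diethyl oxalate
Product: 8 ethyl 2,4,5-trioxodocosanoate
Conditions: LiHMDS (1.1 equiv), THF, −78 °C (6 added slowly); then 7 (2 equiv), −78 → 0 °C; cold 1 M HCl
Reagents that add atoms: none
Why: Crossed Claisen condensation, in which the hindered amide base should deprotonate the unhindered methyl group under kinetic control, the lithium enolate acylates on carbon with non-enolisable diethyl oxalate, and the ethoxide released converts the product into its lithium-chelated 1,3-diketonate, which drives the condensation and, with one equivalent of base, stops the sequence before ring closure.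

**Step 4**
Reactants: 8 ethyl 2,4,5-trioxodocosanoate
Product: 9 3-hexadecyl-2,5-dihydroxy-1,4-benzoquinone
Conditions: KOt-Bu (3 equiv), THF (0.05 M), 0 °C → rt (40 °C if slow), Ar; then 1 M HCl
Reagents that add atoms: none
Why: In the chain numbering of 8, the first equivalent of tert-butoxide forms the C2/C4 diketonate and the second deprotonates C6, the hexadecyl-bearing carbon next to the C5 ketone; this carbanion adds to the ester carbonyl C1, ethoxide leaves, and the 3-hexadecylcyclohexane-1,2,4,5-tetraone formed loses its remaining doubly activated proton to give the dianion of 9, so acidification should deliver the dihydroxyquinone with no change of oxidation level. The closest known reaction type is the Dieckmann condensation of oxalyl ketones, as in the alkoxide-mediated closure of 2,4-dioxoalkanoates (from ketones and dialkyl oxalates) to cyclopentane-1,2,4-triones; here a 1,2-diketone is the carbon acid and the ring is one atom larger. The single six-membered carbocycle closes by a 6-(enolendo)-exo-trig acyl substitution that forms the C1–C6 bond of the chain, which is C2–C3 of the quinone. No stereocentre is formed. The step needs C-acylation at C6 rather than O-acylation or aldol addition: O-acylation gives enol lactones that alkoxide reopens, the diketonate charge switches off C2 and C4 as aldol acceptors so the ester is the only electrophile within reach, and the doubly vinylogous carboxylate dianion of 9 is the sink that drains every equilibrium. Potassium in THF is chosen over lithium so that the diketonate can leave its chelated U-shape and place C1 and C4 cis about the C2–C3 bond, as the ring requires.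

**Step 5**
Reactants: 9 3-hexadecyl-2,5-dihydroxy-1,4-benzoquinone
Product: 10 3-hexadecyl-2-hydroxy-5-methoxy-1,4-benzoquinone (target)
Conditions: MeOH/CH2Cl2, cat. H2SO4, rt, stopped at the mono-ether
Reagents that add atoms: methanol, CO
Why: Vinylogous Fischer esterification, in which acid-catalysed addition–elimination of methanol should occur at the vinylogous acid unit O1–C1–C6–C5–O5, whose carbons are flanked only by C6–H, while the unit around C3 is shielded and made less electrophilic by the hexadecyl group, so the methoxy group ends up at C5 and the hydroxyl next to the chain is kept.

**Compound list**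
1 | octadecanoyl chloride (stearoyl chloride) | CCCCCCCCCCCCCCCCCC(=O)Cl | starting material
2 | N-methoxy-N-methyloctadecanamide | CCCCCCCCCCCCCCCCCC(=O)N(C)OC | intermediate
3 | ethyl vinyl ether | C=COCC | starting material
4 | 1-ethoxyvinyllithium | [Li]C(=C)OCC | intermediate
5 | 2-ethoxyicos-1-en-3-one | CCCCCCCCCCCCCCCCCC(=O)C(=C)OCC | intermediate
6 | icosane-2,3-dione | CCCCCCCCCCCCCCCCCC(=O)C(C)=O | intermediate
7 | diethyl oxalate | CCOC(=O)C(=O)OCC | starting material
8 | ethyl 2,4,5-trioxodocosanoate (isolated as its enol tautomers) | CCCCCCCCCCCCCCCCCC(=O)C(=O)CC(=O)C(=O)OCC | intermediate
9 | 3-hexadecyl-2,5-dihydroxy-1,4-benzoquinone (3-hexadecyl-2,5-dihydroxycyclohexa-2,5-diene-1,4-dione) | CCCCCCCCCCCCCCCCC1=C(O)C(=O)C=C(O)C1=O | intermediate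
10 | 3-hexadecyl-2-hydroxy-5-methoxy-1,4-benzoquinone (achiral) | CCCCCCCCCCCCCCCCC1=C(O)C(=O)C=C(OC)C1=O | target

Total step count: 5
Longest linear sequence: 5 steps (1 → 2 → 6 → 8 → 9 → 10)

**Steps most likely to fail**

Step 4. The second deprotonation at the hindered chain-bearing carbon, or its attack on the ester, may be too slow. Alkoxide-induced loss of the oxalyl unit (retro-Claisen) or intermolecular condensation could then outrun ring closure. The fallback sets out from 5, obtained by ending step 2 with an aqueous NH4Cl quench in place of the acid. LiHMDS in THF at −78 °C and diethyl oxalate 7 should acylate the only enolisable position of 5, the CH2 next to the ketone, to give ethyl 5-ethoxy-3-hexadecyl-2,4-dioxohex-5-enoate F1. Dilute HCl in THF should hydrolyse the enol ether to ethyl 3-hexadecyl-2,4,5-trioxohexanoate F2. KOt-Bu in THF should then close the same tetraone ring from the other side: the unhindered methyl carbanion attacks the ester, so the ring forms through the bond between C6 and its neighbouring carbonyl-level carbon instead of through C2–C3. The fallback returns to the route at 9.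

Step 3. Self-aldol condensation of the electrophilic 1,2-diketone during enolate formation, or proton transfer that moves the enolate to the methylene side before acylation, would erode the precursor. The fallback sets out from 6. LiHMDS is added to 6 and TMSCl in THF at −78 °C (in situ quench), which should trap the kinetic enolate as 2-(trimethylsilyloxy)icos-1-en-3-one F3 before it can meet free diketone. F3 is then C-acylated with ethyl chlorooxoacetate (CH2Cl2, 0 °C → rt, cat. ZnCl2 if needed), a Mukaiyama-type acylation of a silyl enol ether by an acid chloride. The fallback returns to the route at 8.

Step 5. Under the reversible acid conditions the site selectivity may be lost, or methylation may run on to the 2,5-dimethyl ether. The fallback sets out from 9 and changes the mechanism from addition–elimination at a ring carbon to alkylation at oxygen. Trimethylsilyldiazomethane (1.0 equiv, toluene/MeOH, 0 °C) should methylate after proton transfer from the more acidic vinylogous acid, which is the unit around C6–H that carries no alkyl donor. Selection is then by acidity and not by steric access. It gives 10 directly, so no new compound arises (F0).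

**Further compounds**
F1 | step 4 | ethyl 5-ethoxy-3-hexadecyl-2,4-dioxohex-5-enoate (racemic, enolisable centre) | CCOC(=O)C(=O)C(CCCCCCCCCCCCCCCC)C(=O)C(=C)OCC
F2 | step 4 | ethyl 3-hexadecyl-2,4,5-trioxohexanoate (racemic, enolisable centre) | CCOC(=O)C(=O)C(CCCCCCCCCCCCCCCC)C(=O)C(C)=O
F3 | step 3 | 2-(trimethylsilyloxy)icos-1-en-3-one | CCCCCCCCCCCCCCCCCC(=O)C(=C)O[Si](C)(C)C
F0 | step 5 | none | none
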